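Assumption: the target is read as (2S,3'E,7'S,8'R), with chroman locants C2–C8a and side-chain locants C1'–C12' counted outward from C2; the five starting materials 1, 7, 18, 20 and 21 are bought.

## Retrosynthetic overview

1. Target 31 ← MOM removal ← C7' carbinol by catalyst-controlled CBS reduction of ketone 29 ← decarboxylation of β-keto ester 28.
2. Key disconnection C6'–C7': crossed Claisen condensation of the ester enolate of chroman fragment 17 with the non-enolizable α-alkoxy ester 26.
3. 26 (C8', R) ← (S)-lactic acid by Seebach dioxolanone alkylation with homoprenyl iodide 19.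
4. 17 ← Johnson–Claisen rearrangement (sets the E-trisubstituted olefin) of allylic alcohol 15, made from chroman 13 by epoxidation and isomerisation.
5. Rings: the benzene ring is bought; the only ring made is the pyran ring, closed by Pd-catalysed C–O coupling of tertiary alcohol 12, which comes from (S)-linalool 10 (Sharpless epoxidation of geraniol sets C2) and aryl iodide 6 by B-alkyl Suzuki coupling.

## Route

Step 1
Reactants: 1 4-methoxy-2-methylaniline
Product: 2 2-iodo-4-methoxy-6-methylaniline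
Conditions: N-iodosuccinimide (1.0 equiv), MeCN, 0 °C to rt
Reagents that add atoms: N-iodosuccinimide, O=C1CCC(=O)N1I
Why: Electrophilic aromatic iodination is steered by the amino group to its only free ortho position (para is blocked by OMe), placing iodine on the future C4a.

Step 2
Reactants: 2 2-iodo-4-methoxy-6-methylaniline
Product: 4 2-bromo-1-iodo-5-methoxy-3-methylbenzene, via arenediazonium bromide 3 (not isolated)
Conditions: NaNO2, 48% aq. HBr, 0 °C; then CuBr (0.3 equiv), 48% aq. HBr, 60 °C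
Reagents that add atoms: hydrobromic acid, Br
Why: The Sandmeyer reaction replaces the diazotised amino group by bromine, giving the future C8a–Br next to the methyl group and the iodide.

Step 3
Reactants: 4 2-bromo-1-iodo-5-methoxy-3-methylbenzene
Product: 5 4-bromo-3-iodo-5-methylphenol
Conditions: BBr3 (1.2 equiv), CH2Cl2, −78 °C to 0 °C; then H2O
Reagents that add atoms: none
Why: Lewis-acid O-demethylation is done on the robust dihaloarene so that the phenol can later carry a mildly removable group.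

Step 4
Reactants: 5 4-bromo-3-iodo-5-methylphenol
Product: 6 2-bromo-1-iodo-5-(methoxymethoxy)-3-methylbenzene
Conditions: MOMCl (1.3 equiv), iPr2NEt (1.5 equiv), CH2Cl2, 0 °C to rt
Reagents that add atoms: chloromethyl methyl ether, COCCl
Why: Williamson-type acetal protection gives a MOM ether that is stable to organometallic, basic and oxidative steps and leaves under mild acid at the end.

Step 5
Reactants: 7 geraniol
Product: 8 (2S,3S)-2,3-epoxygeraniol
Conditions: Ti(OiPr)4 (5 mol %), L-(+)-diethyl tartrate (7.5 mol %), t-BuOOH (1.5 equiv, anhydrous), 4 Å molecular sieves, CH2Cl2, −20 °C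
Reagents that add atoms: tert-butyl hydroperoxide, CC(C)(C)OO
Why: Sharpless asymmetric epoxidation with L-(+)-tartrate oxidises only the allylic-alcohol olefin and gives the (2S,3S) epoxide, whose tertiary C–O bond becomes the C2–O1 bond of the chroman (2S).

Step 6
Reactants: 8 (2S,3S)-2,3-epoxygeraniol
Product: 9 (2S,3R)-3-(iodomethyl)-2-methyl-2-(4-methylpent-3-en-1-yl)oxirane
Conditions: PPh3 (1.2 equiv), N-iodosuccinimide (1.2 equiv), CH2Cl2, −10 °C to 0 °C
Reagents that add atoms: N-iodosuccinimide, O=C1CCC(=O)N1I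
Why: Appel-type iodination of the primary alcohol under neutral conditions leaves the epoxide and both stereocentres untouched (the descriptor at the CH carbon changes by priority only).

Step 7
Reactants: 9 (2S,3R)-3-(iodomethyl)-2-methyl-2-(4-methylpent-3-en-1-yl)oxirane
Product: 10 (S)-linalool
Conditions: Zn dust (activated, 3 equiv), EtOH, 70 °C
Reagents that add atoms: none
Why: Zinc insertion into the C–I bond followed by β-elimination (reductive epoxide opening) gives the tertiary allylic alcohol without breaking the tertiary C–O bond, so the configuration is retained as S.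

Step 8
Reactants: 10 (S)-linalool; 6 2-bromo-1-iodo-5-(methoxymethoxy)-3-methylbenzene
Product: 12 (S)-1-[2-bromo-5-(methoxymethoxy)-3-methylphenyl]-3,7-dimethyloct-6-en-3-ol, via B-alkyl-9-BBN borane 11 (not isolated)
Conditions: 9-BBN dimer (0.75 equiv), THF, 0 °C to rt; then 6 (0.95 equiv), PdCl2(dppf) (5 mol %), 3 M aq. K3PO4 (3 equiv), DMF, rt to 45 °C
Reagents that add atoms: none
Why: 9-BBN hydroborates only the monosubstituted vinyl group (anti-Markovnikov), and the B-alkyl Suzuki–Miyaura coupling then takes place at the C–I bond in preference to the hindered C–Br bond; the stereocentre is not involved.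

Step 9
Reactants: 12 (S)-1-[2-bromo-5-(methoxymethoxy)-3-methylphenyl]-3,7-dimethyloct-6-en-3-ol
Product: 13 (S)-6-(methoxymethoxy)-2,8-dimethyl-2-(4-methylpent-3-en-1-yl)chroman
Conditions: Pd(OAc)2 (5 mol %), racemic 2-(di-tert-butylphosphino)-1,1'-binaphthyl (6 mol %), Cs2CO3 (1.5 equiv), toluene, 80 °C
Reagents that add atoms: none
Why: Intramolecular Buchwald–Hartwig-type C–O coupling joins the tertiary alkoxide (no hydrogen on the carbinol carbon, so no β-hydride loss) to the aryl carbon, so the C2–O bond is never broken and C2 stays S.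

Step 10
Reactants: 13 (S)-6-(methoxymethoxy)-2,8-dimethyl-2-(4-methylpent-3-en-1-yl)chroman
Product: 14 (2R)-2-[2-(3,3-dimethyloxiran-2-yl)ethyl]-6-(methoxymethoxy)-2,8-dimethylchroman (1:1 epimers at the oxirane carbon; ring stereocentre spatially as in 13)
Conditions: mCPBA (1.05 equiv), CH2Cl2, 0 °C; aq. NaHCO3 wash
Reagents that add atoms: 3-chloroperoxybenzoic acid, OOC(=O)c1cccc(Cl)c1
Why: Prilezhaev epoxidation of the only C=C bond; the new oxirane centre is destroyed two steps later, so the epimer mixture is of no consequence.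

Step 11
Reactants: 14 (2R)-2-[2-(3,3-dimethyloxiran-2-yl)ethyl]-6-(methoxymethoxy)-2,8-dimethylchroman
Product: 15 1-[(2R)-6-(methoxymethoxy)-2,8-dimethylchroman-2-yl]-4-methylpent-4-en-3-ol (1:1 carbinol epimers; ring stereocentre spatially as in 13)
Conditions: Al(OiPr)3 (2 equiv), toluene, 110 °C; aqueous work-up
Reagents that add atoms: none
Why: Aluminium-alkoxide-promoted epoxide-to-allylic-alcohol isomerisation removes a proton from a methyl group of the gem-dimethyl oxirane and gives the secondary alcohol with an isopropenyl group.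

Step 12
Reactants: 15 1-[(2R)-6-(methoxymethoxy)-2,8-dimethylchroman-2-yl]-4-methylpent-4-en-3-ol
Product: 17 methyl (E)-7-[(S)-6-(methoxymethoxy)-2,8-dimethylchroman-2-yl]-4-methylhept-4-enoate, via ketene acetal 16 (not isolated)
Conditions: MeC(OMe)3 (7 equiv), propionic acid (0.1 equiv), 110–125 °C, MeOH distilled off
Reagents that add atoms: trimethyl orthoacetate, CC(OC)(OC)OC
Why: The Johnson–Claisen orthoester rearrangement passes through a chair transition state with the chain equatorial, giving the E-trisubstituted C3'=C4' olefin and adding C6' with its ester handle.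

Step 13
Reactants: 18 5-bromo-2-methylpent-2-ene
Product: 19 5-iodo-2-methylpent-2-ene
Conditions: NaI (3 equiv), acetone, reflux
Reagents that add atoms: sodium iodide, [Na+].[I-]
Why: Finkelstein halide exchange gives the more reactive primary iodide needed for the enolate alkylation.

Step 14
Reactants: 20 (S)-lactic acid; 21 pivalaldehyde
Product: 22 (2S,5S)-2-tert-butyl-5-methyl-1,3-dioxolan-4-one
Conditions: 21 (1.3 equiv), p-TsOH·H2O (cat.), H2SO4 (cat.), pentane, reflux with water separator; crystallisation of the cis isomer from pentane/Et2O at −78 °C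
Reagents that add atoms: none
Why: Acid-catalysed acetalisation (Seebach dioxolanone) stores the lactate chirality in the new acetal centre, the cis isomer being favoured and purified by crystallisation.

Step 15
Reactants: 22 (2S,5S)-2-tert-butyl-5-methyl-1,3-dioxolan-4-one; 19 5-iodo-2-methylpent-2-ene
Product: 24 (2S,5R)-2-tert-butyl-5-methyl-5-(4-methylpent-3-en-1-yl)-1,3-dioxolan-4-one, via lithium enolate 23 (not isolated)
Conditions: LiN(iPr)2 (1.05 equiv), THF, −78 °C; then 19 (1.5 equiv), DMPU, −78 °C to −25 °C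
Reagents that add atoms: none
Why: Enolate alkylation under self-regeneration of stereocentres: the iodide attacks the enolate face opposite the tert-butyl group, so the homoprenyl group takes the place of the former hydrogen and C8' is set as R.

Step 16
Reactants: 24 (2S,5R)-2-tert-butyl-5-methyl-5-(4-methylpent-3-en-1-yl)-1,3-dioxolan-4-one
Product: 25 methyl (R)-2-hydroxy-2,6-dimethylhept-5-enoate
Conditions: NaOMe (0.2 equiv), MeOH, 0 °C to rt
Reagents that add atoms: methanol, CO
Why: Base-catalysed methanolysis (transesterification) opens the acylal lactone and releases pivalaldehyde; the quaternary centre cannot epimerise.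

Step 17
Reactants: 25 methyl (R)-2-hydroxy-2,6-dimethylhept-5-enoate
Product: 26 methyl (R)-2-(methoxymethoxy)-2,6-dimethylhept-5-enoate
Conditions: MOMCl (4 equiv), iPr2NEt (5 equiv), tetrabutylammonium iodide (0.1 equiv), 1,2-dichloroethane, 60 °C
Reagents that add atoms: chloromethyl methyl ether, COCCl
Why: MOM etherification of the tertiary alcohol removes the acidic proton before the enolate step and gives a group that leaves together with the aryl MOM ether at the end.

Step 18
Reactants: 17 methyl (E)-7-[(S)-6-(methoxymethoxy)-2,8-dimethylchroman-2-yl]-4-methylhept-4-enoate; 26 methyl (R)-2-(methoxymethoxy)-2,6-dimethylhept-5-enoate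
Product: 28 methyl (2RS,4R)-4-(methoxymethoxy)-2-{(E)-5-[(S)-6-(methoxymethoxy)-2,8-dimethylchroman-2-yl]-2-methylpent-2-en-1-yl}-4,8-dimethyl-3-oxonon-7-enoate, via lithium ester enolate 27 (not isolated)
Conditions: 17 (1.0 equiv), LiN(iPr)2 (2.2 equiv), THF, −78 °C; then 26 (1.5 equiv), −78 °C to −10 °C; AcOH quench
Reagents that add atoms: none
Why: Crossed Claisen condensation: the enolate of 17 (the only enolizable partner) acylates the non-enolizable α-alkoxy ester 26 to form the C6'–C7' bond that joins the two fragments, the second equivalent of base driving the reaction by deprotonating the β-keto ester; quaternary C8' cannot epimerise.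

Step 19
Reactants: 28 methyl (2RS,4R)-4-(methoxymethoxy)-2-{(E)-5-[(S)-6-(methoxymethoxy)-2,8-dimethylchroman-2-yl]-2-methylpent-2-en-1-yl}-4,8-dimethyl-3-oxonon-7-enoate
Product: 29 (3E,8R)-8-(methoxymethoxy)-1-[(S)-6-(methoxymethoxy)-2,8-dimethylchroman-2-yl]-4,8,12-trimethyltrideca-3,11-dien-7-one
Conditions: LiCl (3 equiv), H2O (2 equiv), DMSO, 140 °C
Reagents that add atoms: none
Why: Krapcho dealkoxycarbonylation removes the auxiliary ester carbon under neutral conditions that spare both MOM ethers and both olefins, and it erases the stereorandom C6' centre.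

Step 20
Reactants: 29 (3E,8R)-8-(methoxymethoxy)-1-[(S)-6-(methoxymethoxy)-2,8-dimethylchroman-2-yl]-4,8,12-trimethyltrideca-3,11-dien-7-one
Product: 30 (3E,7S,8R)-8-(methoxymethoxy)-1-[(S)-6-(methoxymethoxy)-2,8-dimethylchroman-2-yl]-4,8,12-trimethyltrideca-3,11-dien-7-ol
Conditions: (R)-Me-CBS oxazaborolidine [(R)-1-methyl-3,3-diphenyltetrahydro-1H,3H-pyrrolo[1,2-c][1,3,2]oxazaborole] (0.2 equiv), catecholborane (2 equiv), toluene, −78 °C to −40 °C; then MeOH and aqueous work-up
Reagents that add atoms: none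
Why: Corey–Bakshi–Shibata reduction: the (R)-catalyst distinguishes the small CH2 side from the large quaternary C8' side of the ketone and delivers hydride to give the 7'S carbinol under catalyst control, while catecholborane at low temperature leaves the trisubstituted olefins alone (the C7' epimers are diastereomers and separable).

Step 21
Reactants: 30 (3E,7S,8R)-8-(methoxymethoxy)-1-[(S)-6-(methoxymethoxy)-2,8-dimethylchroman-2-yl]-4,8,12-trimethyltrideca-3,11-dien-7-ol
Product: 31 (S)-2-[(3E,7S,8R)-7,8-dihydroxy-4,8,12-trimethyltrideca-3,11-dien-1-yl]-2,8-dimethylchroman-6-ol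
Conditions: conc. aq. HCl (cat.), MeOH/THF, rt to 40 °C
Reagents that add atoms: none
Why: Acid-catalysed acetal cleavage (transacetalisation to dimethoxymethane) removes both MOM groups under conditions too mild to ionise the tertiary alcohol or the olefins, leaving all three stereocentres intact.

## Compound list

1 | 4-methoxy-2-methylaniline | COc1ccc(N)c(C)c1 | starting material
2 | 2-iodo-4-methoxy-6-methylaniline | COc1cc(C)c(N)c(I)c1 | intermediate
3 | 2-iodo-4-methoxy-6-methylbenzenediazonium bromide | COc1cc(C)c([N+]#N)c(I)c1.[Br-] | intermediate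
4 | 2-bromo-1-iodo-5-methoxy-3-methylbenzene | COc1cc(C)c(Br)c(I)c1 | intermediate
5 | 4-bromo-3-iodo-5-methylphenol | Oc1cc(C)c(Br)c(I)c1 | intermediate
6 | 2-bromo-1-iodo-5-(methoxymethoxy)-3-methylbenzene | COCOc1cc(C)c(Br)c(I)c1 | intermediate
7 | geraniol, (E)-3,7-dimethylocta-2,6-dien-1-ol | CC(C)=CCC/C(C)=C/CO | starting material
8 | (2S,3S)-2,3-epoxygeraniol, [(2S,3S)-3-methyl-3-(4-methylpent-3-en-1-yl)oxiran-2-yl]methanol | CC(C)=CCC[C@]1(C)O[C@H]1CO | intermediate
9 | (2S,3R)-3-(iodomethyl)-2-methyl-2-(4-methylpent-3-en-1-yl)oxirane | CC(C)=CCC[C@]1(C)O[C@H]1CI | intermediate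
10 | (S)-linalool, (3S)-3,7-dimethylocta-1,6-dien-3-ol | CC(C)=CCC[C@](C)(O)C=C | intermediate
11 | (3R)-1-(9-borabicyclo[3.3.1]nonan-9-yl)-3,7-dimethyloct-6-en-3-ol (spatially as 10; descriptor changes by priority) | CC(C)=CCC[C@](C)(O)CCB1C2CCCC1CCC2 | intermediate
12 | (S)-1-[2-bromo-5-(methoxymethoxy)-3-methylphenyl]-3,7-dimethyloct-6-en-3-ol | CC(C)=CCC[C@](C)(O)CCc1cc(OCOC)cc(C)c1Br | intermediate
13 | (S)-6-(methoxymethoxy)-2,8-dimethyl-2-(4-methylpent-3-en-1-yl)chroman | CC(C)=CCC[C@@]1(C)CCc2cc(OCOC)cc(C)c2O1 | intermediate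
14 | (2R)-2-[2-(3,3-dimethyloxiran-2-yl)ethyl]-6-(methoxymethoxy)-2,8-dimethylchroman, 1:1 epimers at the oxirane carbon | CC1(C)OC1CC[C@@]1(C)CCc2cc(OCOC)cc(C)c2O1 | intermediate
15 | 1-[(2R)-6-(methoxymethoxy)-2,8-dimethylchroman-2-yl]-4-methylpent-4-en-3-ol, 1:1 carbinol epimers | C=C(C)C(O)CC[C@@]1(C)CCc2cc(OCOC)cc(C)c2O1 | intermediate
16 | (2R)-2-{3-[(1-methoxyethenyl)oxy]-4-methylpent-4-en-1-yl}-6-(methoxymethoxy)-2,8-dimethylchroman, epimers at the side-chain carbon | C=C(C)C(OC(=C)OC)CC[C@@]1(C)CCc2cc(OCOC)cc(C)c2O1 | intermediate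
17 | methyl (E)-7-[(S)-6-(methoxymethoxy)-2,8-dimethylchroman-2-yl]-4-methylhept-4-enoate | COC(=O)CC/C(C)=C/CC[C@@]1(C)CCc2cc(OCOC)cc(C)c2O1 | intermediate
18 | 5-bromo-2-methylpent-2-ene | CC(C)=CCCBr | starting material
19 | 5-iodo-2-methylpent-2-ene | CC(C)=CCCI | intermediate
20 | (S)-lactic acid | C[C@H](O)C(=O)O | starting material
21 | pivalaldehyde, 2,2-dimethylpropanal | CC(C)(C)C=O | starting material
22 | (2S,5S)-2-tert-butyl-5-methyl-1,3-dioxolan-4-one (cis) | C[C@@H]1O[C@H](C(C)(C)C)OC1=O | intermediate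
23 | lithium (2S)-2-tert-butyl-5-methyl-1,3-dioxol-4-olate | CC1=C([O-])O[C@@H](C(C)(C)C)O1.[Li+] | intermediate
24 | (2S,5R)-2-tert-butyl-5-methyl-5-(4-methylpent-3-en-1-yl)-1,3-dioxolan-4-one | C[C@]1(CCC=C(C)C)O[C@H](C(C)(C)C)OC1=O | intermediate
25 | methyl (R)-2-hydroxy-2,6-dimethylhept-5-enoate | C[C@@](O)(CCC=C(C)C)C(=O)OC | intermediate
26 | methyl (R)-2-(methoxymethoxy)-2,6-dimethylhept-5-enoate | C[C@@](OCOC)(CCC=C(C)C)C(=O)OC | intermediate
27 | lithium (4E)-1-methoxy-7-[(S)-6-(methoxymethoxy)-2,8-dimethylchroman-2-yl]-4-methylhepta-1,4-dien-1-olate | COC([O-])=CC/C(C)=C/CC[C@@]1(C)CCc2cc(OCOC)cc(C)c2O1.[Li+] | intermediate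
28 | methyl (2RS,4R)-4-(methoxymethoxy)-2-{(E)-5-[(S)-6-(methoxymethoxy)-2,8-dimethylchroman-2-yl]-2-methylpent-2-en-1-yl}-4,8-dimethyl-3-oxonon-7-enoate | COC(=O)C(C/C(C)=C/CC[C@@]1(C)CCc2cc(OCOC)cc(C)c2O1)C(=O)[C@](C)(OCOC)CCC=C(C)C | intermediate
29 | (3E,8R)-8-(methoxymethoxy)-1-[(S)-6-(methoxymethoxy)-2,8-dimethylchroman-2-yl]-4,8,12-trimethyltrideca-3,11-dien-7-one | CC(C)=CCC[C@@](C)(OCOC)C(=O)CC/C(C)=C/CC[C@@]1(C)CCc2cc(OCOC)cc(C)c2O1 | intermediate
30 | (3E,7S,8R)-8-(methoxymethoxy)-1-[(S)-6-(methoxymethoxy)-2,8-dimethylchroman-2-yl]-4,8,12-trimethyltrideca-3,11-dien-7-ol | CC(C)=CCC[C@@](C)(OCOC)[C@@H](O)CC/C(C)=C/CC[C@@]1(C)CCc2cc(OCOC)cc(C)c2O1 | intermediate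
31 | (S)-2-[(3E,7S,8R)-7,8-dihydroxy-4,8,12-trimethyltrideca-3,11-dien-1-yl]-2,8-dimethylchroman-6-ol | CC(C)=CCC[C@@](C)(O)[C@@H](O)CC/C(C)=C/CC[C@@]1(C)CCc2cc(O)cc(C)c2O1 | target

## Summary

Total step count: 21.
Longest linear sequence: 13 steps (steps 1, 2, 3, 4, 8, 9, 10, 11, 12, 18, 19, 20, 21; compounds 1 → 2 → 4 → 5 → 6 → 12 → 13 → 14 → 15 → 17 → 28 → 29 → 30 → 31).

Steps most likely to fail:

Step 9 (palladium-catalysed ring closure on a doubly ortho-substituted, electron-rich aryl bromide). The fallback closes the ring at the hydroquinone oxidation level instead of by cross-coupling; it sets out from 12 and returns to 13. Bromine–lithium exchange on 12 (n-BuLi, 2.2 equiv, THF, −78 °C), trapping with B(OMe)3 and oxidation (H2O2, aq. NaOH) give the phenol (S)-2-(3-hydroxy-3,7-dimethyloct-6-en-1-yl)-4-(methoxymethoxy)-6-methylphenol F1. Dilute HCl in MeOH with 5 mol % 1,4-benzoquinone then removes the MOM group and cyclises the hydroquinone to (S)-2,8-dimethyl-2-(4-methylpent-3-en-1-yl)chroman-6-ol F2. In this cyclisation the tertiary hydroxyl adds to the carbonyl carbon of the transient quinone and the hemiketal is reduced back to the arene, so the aryl C–O bond is exchanged and the C2–O bond is untouched (retention). MOMCl/iPr2NEt converts F2 into 13.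

Step 15 (alkylation of a thermally fragile enolate with an unactivated, elimination-prone homoallylic iodide). The fallback uses a reactive allylic electrophile and then builds the chain; it sets out from 22 (through enolate 23) and returns to 24. Allyl bromide alkylates 23 trans to the tert-butyl group to give (2S,5R)-5-allyl-2-tert-butyl-5-methyl-1,3-dioxolan-4-one F3. Hydroboration with 9-BBN and oxidation with NaBO3·4H2O give (2S,5R)-2-tert-butyl-5-(3-hydroxypropyl)-5-methyl-1,3-dioxolan-4-one F4. Dess–Martin oxidation gives (2S,5R)-2-tert-butyl-5-methyl-5-(3-oxopropyl)-1,3-dioxolan-4-one F5. Wittig olefination with isopropylidenetriphenylphosphorane (from isopropyltriphenylphosphonium iodide and n-BuLi, THF, −78 °C) then gives 24.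

Step 18 (crossed Claisen condensation onto a hindered α-quaternary ester). The fallback moves the Claisen condensation to a small, unhindered enolate and joins the halves by alkylation; it sets out from 26 and 13 and returns to 29.
- From 26, excess lithium enolate of allyl acetate (THF, −78 °C to 0 °C) gives allyl (R)-4-(methoxymethoxy)-4,8-dimethyl-3-oxonon-7-enoate F6.
- From 13, allylic oxidation of the E-methyl group (SeO2 cat., t-BuOOH, CH2Cl2; NaBH4 work-up) gives (E)-5-[(S)-6-(methoxymethoxy)-2,8-dimethylchroman-2-yl]-2-methylpent-2-en-1-ol F7.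
- CBr4/PPh3 converts F7 into (S)-2-[(E)-5-bromo-4-methylpent-3-en-1-yl]-6-(methoxymethoxy)-2,8-dimethylchroman F8.
- Alkylation of F6 with F8 (K2CO3, acetone) gives allyl (2RS,4R)-4-(methoxymethoxy)-2-{(E)-5-[(S)-6-(methoxymethoxy)-2,8-dimethylchroman-2-yl]-2-methylpent-2-en-1-yl}-4,8-dimethyl-3-oxonon-7-enoate F9.
- Pd(PPh3)4 with morpholine removes the allyl ester with loss of CO2 to give 29.

## Further compounds

F1 | step 9 | (S)-2-(3-hydroxy-3,7-dimethyloct-6-en-1-yl)-4-(methoxymethoxy)-6-methylphenol | CC(C)=CCC[C@](C)(O)CCc1cc(OCOC)cc(C)c1O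
F2 | step 9 | (S)-2,8-dimethyl-2-(4-methylpent-3-en-1-yl)chroman-6-ol | CC(C)=CCC[C@@]1(C)CCc2cc(O)cc(C)c2O1
F3 | step 15 | (2S,5R)-5-allyl-2-tert-butyl-5-methyl-1,3-dioxolan-4-one | C[C@]1(CC=C)O[C@H](C(C)(C)C)OC1=O
F4 | step 15 | (2S,5R)-2-tert-butyl-5-(3-hydroxypropyl)-5-methyl-1,3-dioxolan-4-one | C[C@]1(CCCO)O[C@H](C(C)(C)C)OC1=O
F5 | step 15 | (2S,5R)-2-tert-butyl-5-methyl-5-(3-oxopropyl)-1,3-dioxolan-4-one | C[C@]1(CCC=O)O[C@H](C(C)(C)C)OC1=O
F6 | step 18 | allyl (R)-4-(methoxymethoxy)-4,8-dimethyl-3-oxonon-7-enoate | C=CCOC(=O)CC(=O)[C@](C)(OCOC)CCC=C(C)C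
F7 | step 18 | (E)-5-[(S)-6-(methoxymethoxy)-2,8-dimethylchroman-2-yl]-2-methylpent-2-en-1-ol | OC/C(C)=C/CC[C@@]1(C)CCc2cc(OCOC)cc(C)c2O1
F8 | step 18 | (S)-2-[(E)-5-bromo-4-methylpent-3-en-1-yl]-6-(methoxymethoxy)-2,8-dimethylchroman | BrC/C(C)=C/CC[C@@]1(C)CCc2cc(OCOC)cc(C)c2O1
F9 | step 18 | allyl (2RS,4R)-4-(methoxymethoxy)-2-{(E)-5-[(S)-6-(methoxymethoxy)-2,8-dimethylchroman-2-yl]-2-methylpent-2-en-1-yl}-4,8-dimethyl-3-oxonon-7-enoate | C=CCOC(=O)C(C/C(C)=C/CC[C@@]1(C)CCc2cc(OCOC)cc(C)c2O1)C(=O)[C@](C)(OCOC)CCC=C(C)C
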